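All runs stem from a simulated flask for an exercise, noise included.

Take a closed, stirred vessel with the gas held at 200 mM, a racemate of the two substrates and a single-handed catalyst made from precatalyst, and read what stands in it.

common to all: gas 200 mM (held)
- Tuesday's: left-handed substrate 2 M; right-handed substrate 2 M; precatalyst 15 mol%; run made earlier
- flask: left-handed substrate 2.0 M; right-handed substrate 2.0 M; precatalyst 10 mol%; time 2.5 min

- Tuesday's (time / s: right-handed substrate / %, left-handed substrate / %, left-handed product / %): 25.0: 42, 39, 13; 50.0: 39, 26, 29; 60.0: 29, 21, 32; 90.0: 19, 5, 41

(readings scatter by 2 percentage points)

- catalyst is single-handed; left-handed substrate and right-handed substrate are mirror images of each other, charged as a racemate, each of them at the stated concentration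
- at the start none of the gas is in solution
- no earlier run changes the charge of precatalyst; that part of a forecast is a guess

* whether the excess of right-handed substrate over left-handed substrate among what is left of the two reaches 95% by 2.5 min (no / yes)
* the highest excess of right-handed substrate over left-handed substrate among what is left of the two up to 2.5 min

Divide the rate of loss of left-handed substrate by that of right-handed substrate. Supposing each falls in proportion to itself and to one shared factor, that factor cancels and time drops out. The fractions of their own charges left, l and f, then obey l = f^s. Read s from Tuesday's readings, each taken against its own charge:

s = Σ ln l / Σ ln f = 2.10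

Carry this reading as the selectivity factor. Now draw the excess E against f:

E = (1 − f^(s−1)) / (1 + f^(s−1))

Per part of the charge reacted, E starts at a slope of 0.355 and then steepens. By this rule it passes 36.4% at half of the right-handed charge left and 64.4% at a quarter, then climbs without a peak towards 100%, so by this rule the top stands at the last moment.

Put the clock back with Tuesday's loss of 0.00877 /s of the whole charge, stretched by the ratio of loadings, which is a guess:

f at a quarter: both substrates left 15.2%, reached at 2.50 min

E at 95%: f = 0.0363, both left 1.86%, reached at 2.88 min

Commit to "no", since that moment is later than the time allowed, and to about 64.4%, since the quarter mark falls at the end.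

The forecast says no and 68%, from 48% to 88%, above my figure: “Excess rises monotonically, so the top value comes at 2.5 min”.

The flask gives no and 65.8%, with 83.2% of the charge reacted at 2.50 min.

    reagent + catalyst + left-handed substrate → catalyst + left-handed product (k = 0.851 /M²/s)
    reagent + catalyst + right-handed substrate → catalyst + right-handed product (k = 0.381 /M²/s)
    reagent ⇌ dormant form (K = 33.0, k = 0.0198 /s)
    precatalyst → catalyst (k = 0.0258 /s)
    gas ⇌ reagent, rate k5*(csat - [reagent]) (kL = 0.502 /s)

Carry s back to this flask: 28% of the right-handed charge left gives l = 6.77%, where 5.7% stands. Carry it to the same flask read at 40 s: 85% of the right-handed charge left gives l = 71.1%, and 70% of the left-handed charge stands there.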